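The numbers in the tables come from a simulation with constants of no real substance, and the scatter is random.

Time is what a larger catalyst charge takes from a flask: the same conversion comes sooner, and whatever runs by the clock has done less by then. Here is the problem.

| setting | dawn | autumn | flask |
|---|---|---|---|
| left-handed substrate | 0.80 M | 0.80 M | 0.80 M |
| right-handed substrate | 0.80 M | 0.80 M | 0.80 M |
| partner | 1.7 equiv | 2.6 equiv | 1.20 equiv |
| protic impurity | 0.16 M | 0.16 M | 0.160 M |
| free catalyst | 2 mol% | 2 mol% | 2 mol% |
| added ligand | 31 mM | 31 mM | 31 mM |
| remark | run made earlier | run made earlier |  |

- dawn (time / min: left-handed product / %): 6.00: 6.5; 8.00: 8.4; 12.0: 10.9; 20.0: 15.2; 30.0: 18.9; 50.0: 23.9; 80.0: 27.8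
- autumn (time / min: left-handed product / %): 10.0: 14.2; 20.0: 22.1; 30.0: 28.2; 40.0: 31.6; 50.0: 35.1; 60.0: 36.4; 80.0: 39.7

(each reading ± 0.5 percentage points)

- free catalyst is single-handed; left-handed substrate and right-handed substrate are mirror images of each other, charged as a racemate, each of them at the stated concentration
- no earlier run changes the charge of free catalyst; that part of a forecast is a guess

1. apparent order in free catalyst when 30% of the left-handed substrate and right-handed substrate together are converted (percent change of the rate of making left-handed product for one percent more free catalyst charged)

Build the flask up one process at a time. With the main step by itself, the rate follows the catalyst, so the order is 1. The rate also follows the partner: the dawn and autumn runs differ in partner charge, and at 20.0 min their product readings scale as that charge to the power 0.881, a reading of amounts made that lies close to first order. In the flask, the partner charge of 0.960 M is less than the 1.60 M of both substrates together, so it is the limiting reagent. Assume each converted substrate takes one partner. At the asked conversion, the flask then holds 0.480 M, the partner budget at the mark, before any quenching.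

Now add the protic impurity. If it destroys partner by the clock, the loss shrinks as the time shrinks, and the order gains a surcharge: partner quenched by the mark over budget minus quenched. The readings are of left-handed product, so I guess that 0.0400 M is quenched by the mark, a quarter of the impurity, which gives 0.0909.

Then add the ligand. The flask's catalyst charge of 16.0 mM is about half of the ligand, so more catalyst uses up ligand noticeably. Roughly, the gain is the bound share squared times that ratio, and a guessed share of 0.5 gives 0.129. My reckoning is therefore 1.22.

The forecast is higher, at 1.5 within 1 to 2.4, and says “so this is a guess”.

The flask gives 1.2.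

    free catalyst + left-handed substrate ⇌ catalyst intermediate A (K = 0.250 M⁻¹, k = 1.50 M⁻¹ s⁻¹)
    free catalyst + right-handed substrate ⇌ catalyst intermediate B (K = 1.10 M⁻¹, k = 0.840 M⁻¹ s⁻¹)
    partner + catalyst intermediate A → free catalyst + left-handed product (k = 0.190 M⁻¹ s⁻¹)
    partner + catalyst intermediate B → free catalyst + right-handed product (k = 0.0810 M⁻¹ s⁻¹)
    partner + protic impurity → quenched reagent (k = 2.40 × 10⁻⁴ M⁻¹ s⁻¹)
    free catalyst + added ligand ⇌ idle complex (K = 34.0 M⁻¹, k = 0.0800 M⁻¹ s⁻¹)

At 0.200 h, the idle complex in the flask holds 30.7% of the catalyst charged. Quenched reagent stands at 0.0196 M at 0.200 h and 0.0482 M at 1.00 h, on either side of the mark at 0.356 h. Set against the budget of 0.480 M, these put the surcharge between 0.0426 and 0.112.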